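The disconnection is the bond between the two hydroxyl-bearing carbons of the benzene ring (C3–C4 when the methyl carbon is C1). A six-membered carbocycle with two adjacent oxygenated carbons is the product pattern of an intramolecular acyloin coupling. Sodium reduction of an adipate diester with chlorotrimethylsilane as trap joins the two ester carbons, closes the ring and installs both oxygens as an enediol bis(silyl) ether in one operation. The precursor is open-chain dimethyl 3-methyladipate, whose branch methyl becomes the aryl methyl. Bromine then lifts the ring to the catechol oxidation level and fills the three free positions C2, C5 and C6.

Key step: step 2

Remark on the chemistry: the target has no stereocentre and is achiral, so no enantiocontrol is needed. Racemic 3-methyladipic acid is used because its single stereocentre becomes an sp2 ring carbon on aromatization.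

Step 1
Reactants: 1 3-methyladipic acid (3-methylhexanedioic acid, racemic); 2 methanol
Product: 3 dimethyl 3-methyladipate (dimethyl 3-methylhexanedioate, racemic)
Conditions: MeOH (solvent, large excess), H2SO4 (cat.), reflux; NaHCO3 wash, distillation
Reagents that add atoms: methanol, CO
Why: Fischer esterification, an acid-catalysed acyl substitution pushed to the diester by the excess of methanol; the remote methyl-bearing carbon is not involved.

Step 2
Reactants: 3 dimethyl 3-methyladipate (racemic); 4 chlorotrimethylsilane
Product: 5 4-methyl-1,2-bis(trimethylsilyloxy)cyclohex-1-ene (racemic)
Conditions: Na (4.4 equiv, dispersion), Me3SiCl (4.6 equiv), toluene, reflux, N2, slow addition of 3; filtration under N2, distillation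
Reagents that add atoms: chlorotrimethylsilane, C[Si](C)(C)Cl
Why: Sodium should donate one electron to each ester carbonyl of 3, and the two ketyl radical anions couple carbon to carbon (chain C1 to C6, the later C3–C4 bond of the target); two methoxides then leave to give the 1,2-dione, which takes up two more electrons to form the enediolate that 4 silylates on both oxygens. The closest known reaction type is the acyloin condensation of adipate diesters in its Rühlmann silyl-trapping form. The single six-membered carbocycle closes by head-to-head reductive coupling of the two chain termini, formally a 6-exo-trig attack of one ketyl carbon on the other ester carbonyl, with both oxygens left outside the ring. No stereocentre is formed, since both new ring carbons are sp2, and the existing methyl-bearing centre is untouched and racemic. The selectivity needed is reductive coupling over Dieckmann cyclization and over intermolecular coupling: 4 removes methoxide as MeOSiMe3 so that no alkoxide base accumulates, while slow addition and the favourable six-ring geometry keep the coupling intramolecular. Regiochemistry is not in question because both termini are the same functional group and the chain can close in only one way.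

Step 3
Reactants: 5 4-methyl-1,2-bis(trimethylsilyloxy)cyclohex-1-ene (racemic); 6 bromine
Product: 9 3,4,6-tribromo-5-methylbenzene-1,2-diol, via 4-methylcyclohexane-1,2-dione 7 (not isolated), via 4-methylbenzene-1,2-diol 8 (not isolated)
Conditions: Br2 (1.0 equiv), CH2Cl2, −78 → 0 °C; evaporate (CH2Cl2, Me3SiBr); then Br2 (4.2 equiv, in portions), AcOH, 20 → 50 °C, dark; aq. NaHSO3
Reagents that add atoms: bromine, BrBr
Why: Bromine should first oxidize the enediol bis(silyl) ether to dione 7 with loss of two Me3SiBr (oxidative desilylation), then α-brominate the enol of 7, which loses HBr and tautomerizes to catechol 8 (bromination–dehydrobromination aromatization), and finally substitute the three remaining ring positions, each ortho or para to a hydroxyl (electrophilic aromatic bromination); any ring bromination that runs ahead of aromatization should converge on the same product, and the bisulfite quench should return o-quinone formed by over-oxidation to the catechol.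

Compound list
1 | 3-methyladipic acid (3-methylhexanedioic acid), racemic | OC(=O)CC(C)CCC(=O)O | starting material
2 | methanol | CO | starting material
3 | dimethyl 3-methyladipate (dimethyl 3-methylhexanedioate), racemic | COC(=O)CC(C)CCC(=O)OC | intermediate
4 | chlorotrimethylsilane | C[Si](C)(C)Cl | starting material
5 | 4-methyl-1,2-bis(trimethylsilyloxy)cyclohex-1-ene, racemic | CC1CCC(O[Si](C)(C)C)=C(O[Si](C)(C)C)C1 | intermediate
6 | bromine | BrBr | starting material
7 | 4-methylcyclohexane-1,2-dione, racemic, in equilibrium with its enols | CC1CCC(=O)C(=O)C1 | intermediate (not isolated)
8 | 4-methylbenzene-1,2-diol (4-methylcatechol), achiral | Cc1ccc(O)c(O)c1 | intermediate (not isolated)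
9 | 3,4,6-tribromo-5-methylbenzene-1,2-diol (3,5,6-tribromo-4-methylcatechol), achiral | Cc1c(Br)c(O)c(O)c(Br)c1Br | target

Total step count: 3
Longest linear sequence: 3

Steps most likely to fail

Step 2. Alkoxide-driven Dieckmann cyclization or intermolecular ketyl coupling may overtake the ring-closing reductive coupling, for instance when the sodium surface is passivated or the silyl chloride carries HCl. The moisture-sensitive product may also be hydrolysed during isolation. The fallback sets out from 3 and comes back to the route at 7. Diester 3 would be half-reduced with DIBAL-H (CH2Cl2, −78 °C) to 3-methylhexanedial F1. Intramolecular pinacol coupling with SmI2 in THF would form the same ring bond between the two oxygen-bearing carbons and give 4-methylcyclohexane-1,2-diol F2 as a mixture of diastereomers, whose configuration is irrelevant. Double Swern oxidation (DMSO, (COCl)2, Et3N, −78 °C) would give 7, which is carried through the second stage of step 3 (Br2, AcOH) to 9.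

Step 3. Dehydrobromination may lag behind bromination and leave partly brominated non-aromatic diones. Radical bromination at the benzylic methyl or over-oxidation to the o-quinone with subsequent degradation may also erode the material. The fallback sets out from 5 and comes back to the route at 9, and it separates aromatization from halogenation. Compound 5 would be oxidized with one equivalent of Br2 in CH2Cl2 at −78 °C and 7 isolated by distillation. Dione 7 would be aromatized to 8 by catalytic dehydrogenation over Pd/C in refluxing p-cymene under a nitrogen sweep, with no bromine involved. Purified 8 would then be tribrominated with exactly three equivalents of Br2 in AcOH at 0 → 20 °C in the dark. This fallback makes no compound outside the list (F0).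

Step 1. The equilibrium esterification may stall at the half-ester when water accumulates, and residual acid would consume sodium in step 2. The fallback sets out from 1 and comes back to the route at 3. The dicarboxylate would be alkylated irreversibly on oxygen with MeI and K2CO3 in DMF at room temperature, an SN2 reaction at methyl instead of an acyl substitution. This fallback makes no compound outside the list (F0).

Further compounds
F1 | step 2 | 3-methylhexanedial, racemic | O=CCC(C)CCC=O
F2 | step 2 | 4-methylcyclohexane-1,2-diol, mixture of diastereomers | CC1CCC(O)C(O)C1
F0 | step 3 | none | none
F0 | step 1 | none | none
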